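A plateau is easily read as a reagent used up, so before believing that of the blue run I ask what each row says about the rate at which intermediate B forms.

| flask | substrate | solid reagent | temperature | remark | time |
|---|---|---|---|---|---|
| red | 1 M | 0.75 M | 0 °C | run made earlier |  |
| blue | 1 M | 1.1 M | 30 °C | run made earlier |  |
| Wednesday's | 1.0 M | 1.50 M | 5 °C |  | 20 h |
| Saturday's | 1.0 M | 1.50 M | 30 °C |  | 20 h |
| Friday's | 1.0 M | 1.50 M | 55 °C |  | 20 h |

| run | time / h | intermediate C / % | intermediate A / % | substrate / % | target / % | intermediate B / % |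
|---|---|---|---|---|---|---|
| red | 1.33 | 0 | 14.5 | 84.4 | 0 | 2.0 |
| red | 2.00 | 0.1 | 20.2 | 76.9 | 0.1 | 3.4 |
| red | 3.00 | 0.3 | 28.1 | 67.9 | 0.9 | 4.5 |
| red | 5.00 | 0 | 40.4 | 53.2 | 0 | 6.7 |
| red | 6.00 | 0.7 | 45.3 | 47.7 | 0 | 7.3 |
| red | 10.0 | 0.6 | 57.6 | 32.7 | 0.1 | 9.2 |
| red | 15.0 | 0.9 | 65.9 | 22.8 | 0 | 10.9 |
| blue | 0.417 | 0.1 | 23.6 | 50.1 | 0.1 | 26.0 |
| blue | 0.667 | 0.3 | 20.3 | 44.0 | 0 | 35.2 |
| blue | 0.833 | 0 | 18.5 | 40.5 | 0 | 40.2 |
| blue | 1.33 | 0.5 | 15.6 | 34.3 | 0.1 | 50.6 |
| blue | 2.00 | 0.1 | 13.5 | 29.3 | 0 | 56.4 |
| blue | 3.00 | 0.3 | 12.5 | 26.5 | 0.1 | 60.6 |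
| blue | 4.00 | 0.6 | 12.1 | 26.3 | 0 | 61.2 |

(standard deviation of a reading: 0.3 percentage points)

1. which of these there is most of at the end, counted by the substrate in it, Wednesday's (intermediate C / intermediate A / substrate / intermediate B / target)
2. which of these there is most of at the end, counted by the substrate in it, Saturday's (intermediate C / intermediate A / substrate / intermediate B / target)
3. which of these there is most of at the end, counted by the substrate in it, Friday's (intermediate C / intermediate A / substrate / intermediate B / target)
4. amount of the one of these that there is most of at the end, in percent of the substrate charged, Wednesday's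
5. amount of the one of these that there is most of at the end, in percent of the substrate charged, Saturday's
6. amount of the one of these that there is most of at the end, in percent of the substrate charged, Friday's

- given per volume of solution although it is solid: solid reagent
- at the start none of the solid reagent is in solution

I define κ as the intermediate B gained per hour per unit of substrate present, an apparent first-order constant, and I read it from one row of each run, taking the mean of the charge and the reading as the substrate present over that interval. The red row at 5.00 h gives κ = 0.0175 h⁻¹, and the first blue row gives 0.831 h⁻¹, so together they give an apparent activation energy of 88.6 kJ mol⁻¹. The red and blue runs differ in solid reagent as well as in temperature, so this energy rests on my assumption that κ does not depend on the solid reagent.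

Now I read the last two blue rows. With substrate at 26.3% in the blue run, κ reckons 21.8% of gain in 1.00 h, yet intermediate B moves 0.6 percentage points, far less than that. These rows do not separate a balance with a way back from a used-up reagent; I commit to the balance, and so I keep 61.2% of intermediate B for Saturday's at the same temperature.

For Wednesday's, κ becomes 0.0353 h⁻¹. I freeze substrate at the last red reading, 22.8%, which gives 16.1% of intermediate B and, with intermediate C and target neglected, leaves 61.1% as intermediate A. For Friday's, no row shows the height of the balance, so I give no number of my own.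

The forecast differs from me on Wednesday's and Saturday's: it gives intermediate A at 48% for Wednesday's, intermediate B at 83% for Saturday's and intermediate B at 81% for Friday's, reasoning “Thus 1.5 M should cap B near 83%.”

Wednesday's gives intermediate A at 62.5%. Saturday's gives intermediate B at 61.4%. Friday's gives intermediate B at 77.2%.

    substrate ⇌ intermediate A (K = 2.98, k = 0.00420 min⁻¹, Ea = 97.0 kJ mol⁻¹, ΔH = −53.0 kJ mol⁻¹)
    substrate ⇌ intermediate B (K = 1.34, k = 6.36 × 10⁻⁴ min⁻¹, Ea = 95.0 kJ mol⁻¹, ΔH = 16.0 kJ mol⁻¹)
    substrate + partner ⇌ intermediate C (K = 0.283 M⁻¹, k = 1.41 × 10⁻⁴ M⁻¹ min⁻¹, Ea = 67.0 kJ mol⁻¹, ΔH = −4.00 kJ mol⁻¹)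
    partner + intermediate C ⇌ intermediate D (K = 0.490 M⁻¹, k = 0.0187 M⁻¹ min⁻¹, Ea = 63.0 kJ mol⁻¹, ΔH = 0 kJ mol⁻¹)
    intermediate D → target (k = 0.00160 min⁻¹, Ea = 84.0 kJ mol⁻¹)
    2 partner → homo dimer (k = 0.00159 M⁻¹ min⁻¹, Ea = 75.0 kJ mol⁻¹)
    solid reagent ⇌ partner, rate k7*(cs7 - [partner]) while solid is left; crystals form when [partner] > cs7 (solubility = 0.220 M, k = 0.00306 min⁻¹)
    partner → decomposition product (k = 4.34 × 10⁻⁶ min⁻¹, Ea = 99.0 kJ mol⁻¹)
    (constants at 5 °C)

In Wednesday's, substrate and intermediate A relax with a half-life of 2.06 h, both ways together, which is much shorter than the 20 h of the run, and substrate stands at 22.6% at 10.0 h. With that amount frozen, κ gives 15.9% for Wednesday's against the 17.0% found. For Wednesday's flask run at −20 °C, κ extrapolates to 8.02 × 10⁻⁴ h⁻¹, so substrate frozen at its charge gives 1.60% of intermediate B; that flask holds 1.25%, with 91.0% of substrate.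

The numbers in the tables are simulated for an exercise; noise was put on by code.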